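## Structural features

The target is a C30 onocerane-type diol: two trans-fused 4,4,10-trimethyldecalins joined only by the two-carbon bridge C9–C11–C12–C9′. Each decalin is numbered as a drimane (C3 carbinol, C4 gem-dimethyl, C5 ring-fusion CH, C8 methyl-bearing, C9 bridge-bearing, C10 angular methyl); rings A and B are unprimed in the alkene half and primed in the saturated half. The left half holds the only unsaturation, the trisubstituted C7=C8 alkene, and the stereocentres C3, C5, C9 and C10. The right half holds C3′, C5′, C8′, C9′ and C10′, so nine stereocentres stand in two contiguous arrays (C9–C10–C5 and C8′–C9′–C10′–C5′) plus the two carbinols. Both hydroxyl groups are axial (3α, 3′α) and neopentyl, whereas the C8′ methyl and the bridge bonds at C9 and C9′ are equatorial (8′α, 9β, 9′β) and both ring fusions are 5α-H/10β-CH3. The fragile points are the C7=C8 bond (it can migrate to C8=C9 under acid), the allylic C9–H, and the C3 carbinols (they rearrange if ionised). The real difficulty is that two nearly identical halves must come from one building block, be differentiated at C7–C8, and be joined through C11–C12, a bond flanked by tertiary C9 and C9′ that sit beside quaternary C10 and C10′. The key step exploits ring B of the left half: with C7=C8, the C8 methyl and C5–H it is the skeleton of (R)-carvone, whose isopropenyl carbon maps onto C4 and whose C6 methylene maps onto C10. A tertiary C4 radical made from the isopropenyl group can therefore add to a C3 aldehyde tethered at C10 and close ring A with the gem-dimethyl group and the carbinol in place.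

## Logic of the disconnections

28 ⇐ 27 ⇐ 26 ⇐ 25. No skeletal bond is cut. The two axial carbinols are traced to the 3,3′-diketone because a bulky hydride reduces a 4,4-dimethyl-3-ketone to the axial alcohol. The C3 configuration delivered by ring formation therefore does not matter, and both carbinols leave the stereochemical problem. The demand is equatorial hydride delivery at two remote ketones at once, and desilylation and oxidation that leave C7=C8 where it is.

25 ⇐ 24 ⇐ 22. The C12–O bond is put back (the reverse of a radical deoxygenation). This turns the unfunctionalised bridge into a carbinol that a carbonyl addition can make. The forward demand is thioacylation of a hindered secondary alcohol and a C12 radical that is reduced without touching C7=C8.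

22 ⇐ 14 (through 21) + 20. The cut is C11–C12, the only bond not in a ring and the one that divides the molecule into two C15 units of the same decalin series. The gain is full convergence on two drimane-type partners. The forward demand is addition of a β-branched primary alkyllithium to an α-branched aldehyde faster than its enolisation; the aldehyde is placed on the saturated half because a β,γ-unsaturated aldehyde on the left half would conjugate.

14 ⇐ 13 ⇐ 11 ⇐ 10. The cut is C9–C11 of the left half, taken back through an exocyclic C9=C11 alkene to the C9 ketone. Hydroboration of the diene sets C9 and keeps C7=C8. The demand is methylenation of a neopentyl enone carbonyl and delivery of hydrogen to C9 from the face opposite the C10 methyl.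

20 ⇐ 19 ⇐ 17 ⇐ 16 ⇐ 10. The cut is C9′–C12 of the right half, again through a methylene compound to the C9′ ketone, after saturating C7′–C8′ by enone reduction. C8′ is then set under thermodynamic control next to the ketone and C9′ by the same facial bias as on the left. Both halves thus diverge from 10. The demand is olefination of a 2,2,6-trisubstituted cyclohexanone.

10 ⇐ 9. Only the silyl group is removed. The C3 hydroxyl must be masked through ylide, borane, dissolving-metal, organolithium and stannane chemistry.

9 ⇐ 8. The cut is C3–C4, which opens ring A to a tertiary C4 radical (from an isopropenyl group on C5) and a C3 aldehyde on C10. This removes one ring and one stereocentre and exposes a 5,6,6-trisubstituted carvone. The demand is hydrogen-atom transfer to the isopropenyl group in preference to the enone, and trapping of the alkoxy radical before it reopens.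

8 ⇐ 7 ⇐ 4 + 5. The cut is C10–C1. The three-carbon chain is introduced second so that it enters anti to the isopropenyl group; this fixes C10 and with it the trans ring fusion. The aldehyde is kept as its dioxolane until just before the radical step, an improvement in handling of the sensitive keto aldehyde. The demand is alkylation of a fully substituted enolate with a sluggish primary bromide.

4 ⇐ 1 + 2. The cut is C10–CH3. Kinetic α′-methylation of the enone is routine, and the C10 configuration at this stage is irrelevant.

## Other disconnections considered

Alternative 1: The cut is C4′–C5′ and C9′–C10′ of the saturated half. In the forward step the open-chain (E,E)-isopropenyl dienoate A2 is treated with Fe(acac)3 and PhSiH3. The C4′ radical adds 6-endo to C5′ and the resulting tertiary C10′ radical adds 6-exo to the enoate carbon C9′, giving the decalin acetic ester A1.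
- In its favour: two rings, two C–C bonds and three stereocentres (C5′, C10′, C9′) form in one step, which is better bond and ring economy than the chosen key step. Termination by addition to an enoate is irreversible, which is mechanistically safer than the reversible addition to an aldehyde. A1 already carries C12 and C11.
- Against it: the first closure is a slow 6-endo attack on a trisubstituted alkene that must outrun reduction of the C4′ radical. A2 needs C3′ and C8′ set by separate asymmetric steps in a long acyclic sequence. The facial sense of folding rests on the remote C3′ silyloxy group. Only the saturated half is served, so the left half needs an unrelated synthesis, and the union would have to form C9–C11 at an allylic tertiary carbon beside quaternary C10.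
- Comparison: on structure A1 maps exactly onto the right half. On mechanism the initiation is equal and the cascade more demanding. On step economy the key step is better, but the whole route is expected to be longer because no common intermediate serves both halves.

Alternative 2: The cut is C1–C10 of ring A with the two halves already joined. In the forward step the phenol mesylate A4 is deprotonated and its para carbon C10 displaces the C1 mesylate, giving the cross-conjugated C7 dienone A3 with quaternary C10.
- In its favour: with ring B aromatic, the C9–C11 bond is a benzylic bond that robust arene chemistry can make, so the union problem is easier than in the chosen plan. Quaternary C10 is created in the key step itself by a simple polar alkylation, whereas the chosen plan sets it in an ordinary enolate alkylation.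
- Against it: the planar arene gives no bias at C10 other than the equatorial preference of the C3 silyloxy group in the tether. After A3, C5 and C9 must still be set by reductions of C5=C6 and C8=C9, and the C7 ketone must be converted into the C7=C8 alkene. The right half must come from another route.
- Comparison: on structure the alternative is equal (one ring, one bond) and leaves more stereocentres open. On mechanism it is the more conventional step. On step economy it is expected to be poorer, because carvone supplies C5, C8-methyl and C7=C8 for free in the chosen plan.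

Alternative 3: The cut is C5′–C10′ and C8′–C9′. In the forward step the trienone A6, which holds the finished left half, undergoes an intramolecular Diels–Alder reaction thermally or with Me2AlCl. The silyloxy diene C5′=C6′–C7′=C8′ adds to the C12-activated enone C9′=C10′, and K2CO3–MeOH then frees the C7′ ketone and equilibrates C8′, giving the diketone A5.
- In its favour: both right-half rings, two bonds and three stereocentres are built on the complete left half, and no fragment coupling at a hindered centre is needed, which is better than the chosen plan on the union problem. C8′ is corrected thermodynamically, which is equal to the control used in the chosen plan.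
- Against it: the dienophile has a fully substituted β-carbon and the diene terminus C5′ carries quaternary C4′, so forcing conditions are likely and put the silyloxy diene and C7=C8 at risk. Trans fusion and facial selectivity depend on one transition-state geometry controlled only by C3′. Two ketones (C7′ and C12) must afterwards be removed beside hindered centres.
- Comparison: on structure and bond economy the alternative is the better. On mechanism it is a concerted step with less certain selectivity. On step economy the long linear synthesis of A6 and the two deoxygenations are expected to cancel the gain.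

Key step: step 4

Remark on numbering: drimane numbering is used for each half as defined above; α means the face opposite the C10 (C10′) methyl group.
Assumption (a remark on the chemistry): 4 is used as its mixture of C6 epimers and 22 as its mixture of C12 epimers, because both centres are erased in the following steps.

## Route

Step 1
Reactants: 1 (R)-carvone; 2 iodomethane
Product: 4 (5R,6RS)-2,6-dimethyl-5-(prop-1-en-2-yl)cyclohex-2-en-1-one (6-methylcarvone), via lithium dienolate of carvone 3 (not isolated)
Conditions: LiN(i-Pr)2, THF, −78 °C; MeI, −78 → 0 °C
Reagents that add atoms: iodomethane (2), CI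
Why: Kinetic deprotonation at the α′ methylene gives the cross-conjugated dienolate and C-methylation is a standard enolate alkylation; the new C6 centre is not controlled and need not be, since step 2 erases it.

Step 2
Reactants: 4 6-methylcarvone; 5 2-(2-bromoethyl)-1,3-dioxolane
Product: 7 (5S,6S)-6-[2-(1,3-dioxolan-2-yl)ethyl]-2,6-dimethyl-5-(prop-1-en-2-yl)cyclohex-2-en-1-one (chain trans to isopropenyl), via lithium enolate of 6-methylcarvone 6 (not isolated)
Conditions: LiN(i-Pr)2, THF, −78 → −20 °C; then 5, DMPU, Bu4NI (10 mol %), −20 °C → rt
Reagents that add atoms: 2-(2-bromoethyl)-1,3-dioxolane (5), BrCCC1OCCO1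
Why: Enolate alkylation; the fully substituted enolate should be attacked anti to the adjacent isopropenyl group, which puts the chain trans and the methyl cis to it (future 10β-CH3 against 5α-H). DMPU and in situ iodide exchange should offset the low reactivity of the β-alkoxy primary bromide.

Step 3
Reactants: 7 dioxolane ketone
Product: 8 3-[(1S,6S)-1,3-dimethyl-2-oxo-6-(prop-1-en-2-yl)cyclohex-3-en-1-yl]propanal
Conditions: 2 M aq. HCl, THF, rt
Reagents that add atoms: water, O
Why: Acid-catalysed acetal hydrolysis; dilute aqueous acid at room temperature should leave the isopropenyl group and the enone untouched, and the quaternary α′ carbon cannot epimerise. The aldehyde is used at once.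

Step 4
Reactants: 8 keto aldehyde
Product: 9 (4aS,6S,8aS)-6-hydroxy-2,5,5,8a-tetramethyl-4a,5,6,7,8,8a-hexahydronaphthalen-1(4H)-one (3β-hydroxy enone of rings A and B: C9 ketone, C7=C8, 5α-H, 10β-CH3)
Conditions: Fe(acac)3 (30 mol %), PhSiH3 (2.5 equiv), degassed EtOH, 60 °C, slow addition of 8, 0.02 M
Reagents that add atoms: none
Why: Proposed new method: an iron hydride formed from Fe(acac)3 and PhSiH3 in EtOH should transfer a hydrogen atom to the CH2 terminus of the isopropenyl group, the most electron-rich and least hindered π bond of 8, giving the tertiary C4 radical, which closes ring A by 6-exo-trig addition to the aldehyde carbon C3 through a chair-like transition state on the existing ring B. The C3 alkoxy radical is expected to be reduced at once by the divalent iron left from the first step to a trivalent iron alkoxide that ethanol releases as 9, which is what makes the otherwise reversible addition productive. The closest known reaction types are the Fe(acac)3/PhSiH3 cyclisation of alkene-tethered ketones to tertiary cycloalkanols and the stannane-mediated 6-exo cyclisation of alkyl radicals onto aldehydes; the extension is the aldehyde acceptor under iron hydride conditions. Ring A can only be trans-fused, because the radical-bearing carbon on C5 and the tether on C10 are already trans and neither centre is touched. The one new stereocentre, C3, should be set by the iron-bound oxygen taking the pseudo-equatorial position in the chair, giving the 3β alcohol; the 3α epimer would be carried forward equally, since C3 passes through the ketone in 27. The selectivity needed is hydrogen-atom transfer to the isopropenyl group in the presence of the α-methyl enone and the aldehyde. It rests on the higher reactivity of 1,1-disubstituted donor alkenes, on the fact that the radical can reach the enone only through a 4- or 5-membered ring of the wrong polarity, and on dilution to suppress intermolecular addition to the enone.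

Step 5
Reactants: 9 3β-hydroxy enone
Product: 10 3β-(tert-butyldimethylsilyloxy) enone (silyl ether of 9)
Conditions: TBSOTf, 2,6-lutidine, CH2Cl2, 0 °C
Reagents that add atoms: tert-butyldimethylsilyl trifluoromethanesulfonate, CC(C)(C)[Si](C)(C)OS(=O)(=O)C(F)(F)F
Why: Silylation of a hindered equatorial neopentyl alcohol needs the silyl triflate; the enone has no α′ hydrogen and should be inert. The ether should survive ylides, boranes, Li/NH3, t-BuLi and stannane, and is cleaved by fluoride.

Step 6
Reactants: 10 silyl ether enone
Product: 11 3β-(tert-butyldimethylsilyloxy)drima-7,9(11)-diene (exocyclic C9=CH2)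
Conditions: Ph3PCH3Br, KOt-Bu, toluene, 90 °C
Reagents that add atoms: methyltriphenylphosphonium bromide, C[P+](c1ccccc1)(c1ccccc1)c1ccccc1.[Br-]
Why: Wittig methylenation; the carbonyl is neopentyl and conjugated, hence excess salt-free ylide at elevated temperature, and the only enolisation open to it (γ-deprotonation) is reversible. No stereocentre is formed.

Step 7
Reactants: 11 diene
Product: 13 3β-(tert-butyldimethylsilyloxy)drim-7-en-11-ol (9α-H), via B-alkyl-9-BBN adduct at C11 12 (not isolated)
Conditions: 9-BBN, THF, 0 °C → rt; then aq. NaOH, H2O2, 0 °C → rt
Reagents that add atoms: hydrogen peroxide, OO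
Why: Hydroboration–oxidation; 9-BBN should add only to the exocyclic 1,1-disubstituted end of the diene with boron on C11, leaving the hindered trisubstituted C7=C8 bond. Hydrogen is delivered to C9 from the α face, anti to the axial C10 methyl, as in hydride additions to such angularly methylated decalones, which sets 9α-H with C11 β and pseudo-equatorial.

Step 8
Reactants: 13 homoallylic alcohol
Product: 14 3β-(tert-butyldimethylsilyloxy)-11-iododrim-7-ene
Conditions: I2, PPh3, imidazole, CH2Cl2, 0 °C → rt
Reagents that add atoms: iodine, II
Why: Appel-type iodination of a β-branched primary alcohol by SN2 displacement of the alkoxyphosphonium ion; no cation is formed, so the homoallylic alkene should not participate and C9 is untouched.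

Step 9
Reactants: 10 silyl ether enone
Product: 16 (8βH)-3β-(tert-butyldimethylsilyloxy)-11-nordriman-9-one (C8 methyl α, equatorial), via lithium enolate at C8–C9 15 (not isolated)
Conditions: Li, NH3(l), THF, t-BuOH (1.1 equiv), −78 °C; NH4Cl; then NaOMe (cat.), MeOH, rt
Reagents that add atoms: none
Why: Dissolving-metal reduction of the enone gives the C8–C9 enolate regiospecifically; protonation and base equilibration should place the C8 methyl equatorial (α), because the β epimer would be 1,3-diaxial to the C10 methyl.

Step 10
Reactants: 16 saturated ketone
Product: 17 (8βH)-3β-(tert-butyldimethylsilyloxy)drim-9(11)-ene (exocyclic C9=CH2, 8α-CH3)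
Conditions: Ph3PCH3Br, KOt-Bu, toluene, 110 °C
Reagents that add atoms: methyltriphenylphosphonium bromide, C[P+](c1ccccc1)(c1ccccc1)c1ccccc1.[Br-]
Why: Wittig methylenation under forcing conditions, as used for 2,2,6-trisubstituted cyclohexanones; any enolisation returns the more stable 8α epimer, so C8 should not be lost.

Step 11
Reactants: 17 methylene compound
Product: 19 (8βH,9αH)-3β-(tert-butyldimethylsilyloxy)driman-11-ol (8α-CH3, 9β-CH2OH; the carbinol carbon is C12 of the target), via B-alkyl-9-BBN adduct 18 (not isolated)
Conditions: 9-BBN, THF, 65 °C; then aq. NaOH, H2O2, 0 °C → rt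
Reagents that add atoms: hydrogen peroxide, OO
Why: Hydroboration–oxidation with boron on the exocyclic carbon; hydrogen should add to C9′ from the α face, away from the axial C10′ methyl, giving the equatorial 9′β-CH2OH next to the equatorial 8′α-methyl.

Step 12
Reactants: 19 primary alcohol
Product: 20 (8βH,9αH)-3β-(tert-butyldimethylsilyloxy)driman-11-al (9β-CHO)
Conditions: Dess–Martin periodinane, CH2Cl2, 0 °C → rt
Reagents that add atoms: none
Why: Dess–Martin oxidation under near-neutral conditions; the α-centre C9′ already has the more stable equatorial configuration and should not epimerise.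

Step 13
Reactants: 14 left-half iodide; 20 right-half aldehyde
Product: 22 3β,3′β-bis(tert-butyldimethylsilyloxy) C12 carbinol of the tetracycle (C11–C12 bond formed; both C12 epimers), via C11 alkyllithium 21 (not isolated)
Conditions: 14, t-BuLi (2.1 equiv), Et2O–pentane, −78 °C; then 20, −78 → 0 °C; aq. NH4Cl
Reagents that add atoms: none
Why: Iodine–lithium exchange gives the primary alkyllithium without touching the allylic C9–H, and its 1,2-addition to the non-conjugated α-branched aldehyde forms C11–C12, as aryl- and alkyllithiums add to drimane-type 11-aldehydes. The C12 carbinol centre is not controlled and is removed in step 15.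

Step 14
Reactants: 22 C12 carbinol; 2 iodomethane
Product: 24 S-methyl xanthate of 22 at C12, via sodium xanthate salt 23 (not isolated)
Conditions: NaH, imidazole (cat.), THF, 0 → 50 °C; CS2; then MeI, rt
Reagents that add atoms: carbon disulfide, S=C=S; iodomethane (2), CI
Why: First half of a Barton–McCombie deoxygenation; the small electrophile CS2 should reach the hindered alkoxide where bulkier thioacylating agents might not.

Step 15
Reactants: 24 xanthate
Product: 25 3β,3′β-bis(tert-butyldimethylsilyloxy) tetracycle (C11 and C12 both CH2; C7=C8, 8′α-CH3, 9α-H, 9′α-H)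
Conditions: Bu3SnH, AIBN (cat.), toluene, 100 °C
Reagents that add atoms: none
Why: Barton–McCombie radical deoxygenation; the secondary C12 radical has no favourable cyclisation onto C7=C8 (it would be 4-exo or 5-endo) and should simply be reduced by the stannane, leaving the silyl ethers and the alkene.

Step 16
Reactants: 25 bis-silyl ether
Product: 26 3β,3′β-diol of the tetracycle
Conditions: Bu4NF, THF, 60 °C
Reagents that add atoms: none
Why: Fluoride-mediated desilylation; heating is needed for the two neopentyl secondary ethers, and basic fluoride avoids the acid that could move C7=C8.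

Step 17
Reactants: 26 diol
Product: 27 3,3′-diketone of the tetracycle
Conditions: Dess–Martin periodinane, CH2Cl2, rt
Reagents that add atoms: none
Why: Dess–Martin oxidation of both secondary alcohols; C4 and C4′ are quaternary, so there is nothing to epimerise, and the isolated alkene is inert.

Step 18
Reactants: 27 diketone
Product: 28 target CNP0194061.3 (3α,3′α-diol)
Conditions: KBH(s-Bu)3, THF, −78 → 0 °C; H2O
Reagents that add atoms: none
Why: Bulky trialkylborohydride reduction; the reagent cannot pass the axial hydrogens at C1 and C5 (C1′ and C5′) and should attack each 4,4-dimethyl-3-ketone from the equatorial direction, giving the axial 3α and 3′α alcohols, as is usual for 3-oxo triterpenoids.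

## Compound list

1 | (R)-carvone | CC1=CC[C@@H](C(C)=C)CC1=O | starting material
2 | iodomethane | CI | starting material
3 | lithium cross-conjugated dienolate of carvone (O–Li on C1, C1=C6, C2=C3), not isolated | CC1=CC[C@@H](C(C)=C)C=C1O[Li] | intermediate
4 | (5R,6RS)-2,6-dimethyl-5-(prop-1-en-2-yl)cyclohex-2-en-1-one (6-methylcarvone, C6 epimers) | CC1=CC[C@@H](C(C)=C)C(C)C1=O | intermediate
5 | 2-(2-bromoethyl)-1,3-dioxolane | BrCCC1OCCO1 | starting material
6 | lithium enolate of 6-methylcarvone (C1(OLi)=C6(CH3)), not isolated | CC1=CC[C@@H](C(C)=C)C(C)=C1O[Li] | intermediate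
7 | (5S,6S)-6-[2-(1,3-dioxolan-2-yl)ethyl]-2,6-dimethyl-5-(prop-1-en-2-yl)cyclohex-2-en-1-one | CC1=CC[C@@H](C(C)=C)[C@](C)(CCC2OCCO2)C1=O | intermediate
8 | 3-[(1S,6S)-1,3-dimethyl-2-oxo-6-(prop-1-en-2-yl)cyclohex-3-en-1-yl]propanal (precursor of the key step) | CC1=CC[C@@H](C(C)=C)[C@](C)(CCC=O)C1=O | intermediate
9 | (4aS,6S,8aS)-6-hydroxy-2,5,5,8a-tetramethyl-4a,5,6,7,8,8a-hexahydronaphthalen-1(4H)-one (3β-hydroxy enone, product of the key step) | CC1=CC[C@H]2C(C)(C)[C@@H](O)CC[C@]2(C)C1=O | intermediate
10 | 3β-(tert-butyldimethylsilyloxy) enone (silyl ether of 9) | CC1=CC[C@H]2C(C)(C)[C@@H](O[Si](C)(C)C(C)(C)C)CC[C@]2(C)C1=O | intermediate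
11 | 3β-(tert-butyldimethylsilyloxy)drima-7,9(11)-diene | CC1=CC[C@H]2C(C)(C)[C@@H](O[Si](C)(C)C(C)(C)C)CC[C@]2(C)C1=C | intermediate
12 | 9-[3β-(tert-butyldimethylsilyloxy)drim-7-en-11-yl]-9-borabicyclo[3.3.1]nonane, not isolated | CC1=CC[C@H]2C(C)(C)[C@@H](O[Si](C)(C)C(C)(C)C)CC[C@]2(C)[C@H]1CB1C2CCCC1CCC2 | intermediate
13 | 3β-(tert-butyldimethylsilyloxy)drim-7-en-11-ol (9α-H) | CC1=CC[C@H]2C(C)(C)[C@@H](O[Si](C)(C)C(C)(C)C)CC[C@]2(C)[C@H]1CO | intermediate
14 | 3β-(tert-butyldimethylsilyloxy)-11-iododrim-7-ene | CC1=CC[C@H]2C(C)(C)[C@@H](O[Si](C)(C)C(C)(C)C)CC[C@]2(C)[C@H]1CI | intermediate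
15 | lithium enolate (C8=C9–OLi) of 16, not isolated | CC=1CC[C@H]2C(C)(C)[C@@H](O[Si](C)(C)C(C)(C)C)CC[C@]2(C)C=1O[Li] | intermediate
16 | (8βH)-3β-(tert-butyldimethylsilyloxy)-11-nordriman-9-one (8α-CH3) | C[C@@H]1CC[C@H]2C(C)(C)[C@@H](O[Si](C)(C)C(C)(C)C)CC[C@]2(C)C1=O | intermediate
17 | (8βH)-3β-(tert-butyldimethylsilyloxy)drim-9(11)-ene | C[C@@H]1CC[C@H]2C(C)(C)[C@@H](O[Si](C)(C)C(C)(C)C)CC[C@]2(C)C1=C | intermediate
18 | 9-[(8βH,9αH)-3β-(tert-butyldimethylsilyloxy)driman-11-yl]-9-borabicyclo[3.3.1]nonane, not isolated | C[C@@H]1CC[C@H]2C(C)(C)[C@@H](O[Si](C)(C)C(C)(C)C)CC[C@]2(C)[C@H]1CB1C2CCCC1CCC2 | intermediate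
19 | (8βH,9αH)-3β-(tert-butyldimethylsilyloxy)driman-11-ol | C[C@@H]1CC[C@H]2C(C)(C)[C@@H](O[Si](C)(C)C(C)(C)C)CC[C@]2(C)[C@H]1CO | intermediate
20 | (8βH,9αH)-3β-(tert-butyldimethylsilyloxy)driman-11-al | C[C@@H]1CC[C@H]2C(C)(C)[C@@H](O[Si](C)(C)C(C)(C)C)CC[C@]2(C)[C@H]1C=O | intermediate
21 | [3β-(tert-butyldimethylsilyloxy)drim-7-en-11-yl]lithium, not isolated | CC1=CC[C@H]2C(C)(C)[C@@H](O[Si](C)(C)C(C)(C)C)CC[C@]2(C)[C@H]1C[Li] | intermediate
22 | 3β,3′β-bis(tert-butyldimethylsilyloxy) tetracycle with C12 carbinol (C12 epimers) | CC1=CC[C@H]2C(C)(C)[C@@H](O[Si](C)(C)C(C)(C)C)CC[C@]2(C)[C@H]1CC(O)[C@H]1[C@H](C)CC[C@H]2C(C)(C)[C@@H](O[Si](C)(C)C(C)(C)C)CC[C@]12C | intermediate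
23 | sodium O-alkyl dithiocarbonate (xanthate salt) of 22, not isolated | CC1=CC[C@H]2C(C)(C)[C@@H](O[Si](C)(C)C(C)(C)C)CC[C@]2(C)[C@H]1CC(OC(=S)[S-])[C@H]1[C@H](C)CC[C@H]2C(C)(C)[C@@H](O[Si](C)(C)C(C)(C)C)CC[C@]12C.[Na+] | intermediate
24 | O-alkyl S-methyl dithiocarbonate (xanthate) of 22 | CC1=CC[C@H]2C(C)(C)[C@@H](O[Si](C)(C)C(C)(C)C)CC[C@]2(C)[C@H]1CC(OC(=S)SC)[C@H]1[C@H](C)CC[C@H]2C(C)(C)[C@@H](O[Si](C)(C)C(C)(C)C)CC[C@]12C | intermediate
25 | 3β,3′β-bis(tert-butyldimethylsilyloxy) tetracycle (C7=C8, 8′α-CH3) | CC1=CC[C@H]2C(C)(C)[C@@H](O[Si](C)(C)C(C)(C)C)CC[C@]2(C)[C@H]1CC[C@H]1[C@H](C)CC[C@H]2C(C)(C)[C@@H](O[Si](C)(C)C(C)(C)C)CC[C@]12C | intermediate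
26 | 3β,3′β-diol of the tetracycle | CC1=CC[C@H]2C(C)(C)[C@@H](O)CC[C@]2(C)[C@H]1CC[C@H]1[C@H](C)CC[C@H]2C(C)(C)[C@@H](O)CC[C@]12C | intermediate
27 | 3,3′-diketone of the tetracycle | CC1=CC[C@H]2C(C)(C)C(=O)CC[C@]2(C)[C@H]1CC[C@H]1[C@H](C)CC[C@H]2C(C)(C)C(=O)CC[C@]12C | intermediate
28 | CNP0194061.3 (3α,3′α-diol) | CC1=CC[C@H]2C(C)(C)[C@H](O)CC[C@]2(C)[C@H]1CC[C@H]1[C@H](C)CC[C@H]2C(C)(C)[C@H](O)CC[C@]12C | target

## Step count and least certain steps

Total: 18 steps. Longest linear sequence: 15 steps (steps 1–5, 9–12 and 13–18); the left branch (steps 6–8) is one step shorter.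

Step 4 (key step, proposed new method). The likely failure is loss of the C4 radical before closure, by a second hydrogen-atom transfer or by a 1,5-hydrogen shift from C2. Reopening of the C3 alkoxy radical by β-scission faster than its reduction is a second risk, and competing reduction or acetalisation of the aldehyde in the ethanolic silane medium a third. The fallback uses known stannane chemistry and sets out from 8. Anhydrous HBr in CH2Cl2 at −20 °C should add in the Markovnikov sense to the isopropenyl group to give the tertiary bromide F1. Slow addition of Bu3SnH with AIBN in benzene at 80 °C should then generate the same C4 radical in a chain process, and the alkoxy radical formed by 6-exo closure onto the aldehyde is trapped by the stannane faster than the open alkyl radical. The fallback comes back to the route at 9.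

Step 2. The likely failure is slow C-alkylation of the crowded enolate, which lets elimination of the bromide and proton transfer take over. The fallback sets out from 4. The same enolate is added in a Michael reaction to methyl acrylate (LiN(i-Pr)2, THF, −78 °C), again anti to the isopropenyl group, giving the keto ester F2. i-Bu2AlH then reduces ester and ketone to the diol F3, and a double Dess–Martin oxidation restores the enone and forms the aldehyde. The fallback comes back at 8.

Step 7 (and with it step 6). The likely failures are incomplete methylenation of the hindered enone through reversible γ-enolisation, and poor facial or positional selectivity in the hydroboration of the diene. The fallback sets out from 10 and fixes C9 by a suprafacial sigmatropic shift.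
- Epoxidation with H2O2 and NaOH should give the 7α,8α-epoxy ketone F4.
- Wharton transposition (N2H4·H2O, AcOH, MeOH) gives the 7α-hydroxy C8=C9 allylic alcohol F5.
- MnO2 oxidation gives the transposed enone F6.
- Reduction with NaBH4 and CeCl3·7H2O from the α face gives the 7β-alcohol F7.
- KH and Bu3SnCH2I give the stannylmethyl ether F8.
- n-BuLi at −78 °C triggers a Still–Wittig [2,3] rearrangement that carries CH2OH from the 7β oxygen to the β face of C9 and moves the alkene to C7=C8.

The fallback comes back at 13.

Step 10. The likely failure is enolisation and steric blocking of the 2,2,6-trisubstituted ketone, so that olefination stalls. The fallback sets out from 13, which the left branch already supplies. Hydroxyl-directed hydrogenation with [Ir(cod)(PCy3)(py)]PF6 and H2 in CH2Cl2 should deliver hydrogen to the β face of C7=C8, the face of the C11 hydroxyl, giving the 8α-methyl compound directly. It makes no new compound (F0) and comes back at 19, bypassing steps 9–11.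

Step 13. The likely failure is enolisation of the hindered aldehyde by the basic alkyllithium, or steric retardation of the addition, returning both fragments in reduced or epimerised form. The fallback sets out from 14. Heating with PPh3 in MeCN gives the phosphonium iodide F9. Its ylide (NaN(SiMe3)2, THF, −78 °C), which is far less basic, should condense with 20 to give the (Z)-C11=C12 alkene F10. Diimide (TsNHNH2, NaOAc, aqueous DME, reflux) should reduce the disubstituted alkene in preference to the trisubstituted C7=C8 bond. The fallback comes back at 25.

## Further compounds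

F1 | step 4 | tertiary bromide from Markovnikov addition of HBr to the isopropenyl group of 8 | CC1=CC[C@@H](C(C)(C)Br)[C@](C)(CCC=O)C1=O
F2 | step 2 | methyl 3-[1,3-dimethyl-2-oxo-6-(prop-1-en-2-yl)cyclohex-3-en-1-yl]propanoate (chain trans to isopropenyl) | CC1=CC[C@@H](C(C)=C)[C@](C)(CCC(=O)OC)C1=O
F3 | step 2 | diol from reduction of F2 (ring carbinol epimers) | CC1=CC[C@@H](C(C)=C)[C@](C)(CCCO)C1O
F4 | step 7 | 7α,8α-epoxy ketone of 10 | C[C@@]12O[C@@H]1C[C@H]1C(C)(C)[C@@H](O[Si](C)(C)C(C)(C)C)CC[C@]1(C)C2=O
F5 | step 7 | 3β-(tert-butyldimethylsilyloxy)-11-nordrim-8-en-7α-ol | CC1=C[C@@]2(C)CC[C@H](O[Si](C)(C)C(C)(C)C)C(C)(C)[C@@H]2C[C@H]1O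
F6 | step 7 | 3β-(tert-butyldimethylsilyloxy)-11-nordrim-8-en-7-one | CC1=C[C@@]2(C)CC[C@H](O[Si](C)(C)C(C)(C)C)C(C)(C)[C@@H]2CC1=O
F7 | step 7 | 3β-(tert-butyldimethylsilyloxy)-11-nordrim-8-en-7β-ol | CC1=C[C@@]2(C)CC[C@H](O[Si](C)(C)C(C)(C)C)C(C)(C)[C@@H]2C[C@@H]1O
F8 | step 7 | 7β-(tributylstannylmethoxy) ether of F7 | CC1=C[C@@]2(C)CC[C@H](O[Si](C)(C)C(C)(C)C)C(C)(C)[C@@H]2C[C@@H]1OC[Sn](CCCC)(CCCC)CCCC
F0 | step 10 | none | none
F9 | step 13 | [3β-(tert-butyldimethylsilyloxy)drim-7-en-11-yl]triphenylphosphonium iodide | CC1=CC[C@H]2C(C)(C)[C@@H](O[Si](C)(C)C(C)(C)C)CC[C@]2(C)[C@H]1C[P+](c1ccccc1)(c1ccccc1)c1ccccc1.[I-]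
F10 | step 13 | (Z)-C11=C12 alkene, bis-silyl ether of the tetracycle | CC1=CC[C@H]2C(C)(C)[C@@H](O[Si](C)(C)C(C)(C)C)CC[C@]2(C)[C@H]1/C=C\[C@H]1[C@H](C)CC[C@H]2C(C)(C)[C@@H](O[Si](C)(C)C(C)(C)C)CC[C@]12C
A1 | alternative 1 | right-half decalin C12-acetic methyl ester, 3′β-silyl ether | COC(=O)C[C@H]1[C@H](C)CC[C@H]2C(C)(C)[C@@H](O[Si](C)(C)C(C)(C)C)CC[C@]12C
A2 | alternative 1 | open-chain (E,E)-isopropenyl dienoate precursor | CC(=C)[C@@H](O[Si](C)(C)C(C)(C)C)CC/C(C)=C/CC[C@@H](C)/C=C/C(=O)OC
A3 | alternative 2 | cross-conjugated C7 dienone with ring A closed | CC1=C(CC[C@H]3[C@H](C)CC[C@H]4C(C)(C)[C@@H](O[Si](C)(C)C(C)(C)C)CC[C@]34C)[C@@]2(C)CC[C@H](O[Si](C)(C)C(C)(C)C)C(C)(C)C2=CC1=O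
A4 | alternative 2 | phenol with C1 mesylate tether on C5 | Cc1c(O)cc(C(C)(C)[C@@H](O[Si](C)(C)C(C)(C)C)CCOS(C)(=O)=O)c(C)c1CC[C@H]1[C@H](C)CC[C@H]2C(C)(C)[C@@H](O[Si](C)(C)C(C)(C)C)CC[C@]12C
A5 | alternative 3 | tetracyclic C7′,C12 diketone, 3β,3′β-bis-silyl ether | CC1=CC[C@H]2C(C)(C)[C@@H](O[Si](C)(C)C(C)(C)C)CC[C@]2(C)[C@H]1CC(=O)[C@H]1[C@H](C)C(=O)C[C@H]2C(C)(C)[C@@H](O[Si](C)(C)C(C)(C)C)CC[C@]12C
A6 | alternative 3 | left-half trienone with triethylsilyloxy diene | CC1=CC[C@H]2C(C)(C)[C@@H](O[Si](C)(C)C(C)(C)C)CC[C@]2(C)[C@H]1CC(=O)/C=C(\C)CC[C@H](O[Si](C)(C)C(C)(C)C)C(C)(C)/C=C/C(O[Si](CC)(CC)CC)=C/C
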